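## Analysis of the target

Target 16 is a flavone: benzo ring A is fused to the 4-pyranone ring C, and aryl ring B sits on C2. It has no stereocentre, and the only alkene outside the aromatic system is the trisubstituted one of the prenyl ether, which has no geometry to set. Ring A is a 1,2,3,5-tetraoxygenated benzene whose four oxygens are all different: the ring oxygen O1 on C8a, a methoxy group on C8, the prenyl ether on C7 and a free hydroxyl on C5. Only C6 carries hydrogen. Ring C bears a methoxy group on the enol-ether carbon C3, and ring B is a guaiacol with a free 4'-hydroxyl. The sensitive groups are the aryl prenyl ether (it ionises in acid, is hydrogenated, and reacts with halogen electrophiles), C2 of the chromone (hard nucleophiles add there and open ring C), and the 5-OH/C4=O pair, which under hot acid allows ring C to reclose onto the other ortho oxygen and scramble the 5,7,8 pattern to 5,6,7. The synthesis is hard for four reasons: one of the two oxygens ortho to C4a must be chosen as O1, C3 needs an oxygen, 7-OH must be told apart from 4'-OH, and the prenyl group can only arrive after all electrophilic and reductive chemistry. The strategy rests on the fact that C4, C3 and C2 are the carbonyl, α- and β-carbons of a ring A aryl ynone. A methoxy oxygen on the C8a carbon can add to the β-carbon (C2) once an electrophile activates the triple bond, and that electrophile is left on C3, where the methoxy group is needed.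

## Retrosynthetic reasoning

**O4'–acetal (16 from 15).** The last bond cut is the methoxymethyl acetal on O4'. The 4'-hydroxyl must be masked while O7 is alkylated, and an acetal is the one mask that survives the hot basic step earlier in the route. The forward reaction has to cleave the acetal without ionising the prenyl ether.

**O7–prenyl (15 from 14).** The C7–O–allyl bond is cut next, because the prenyl alkene tolerates neither a halonium reagent nor hydrogenolysis. In 14 the 5-OH is tied up in a hydrogen bond to C4=O and O4' is masked, so O7 is the only oxygen that should be alkylated.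

**C3–OMe (14 from 13).** The C3–O bond is traced back to a C3–I bond. Copper-mediated exchange with a methoxide source is the forward step. The same basic alcohol is expected to remove the ester on O5 and the silyl ether on O7, so one step replaces three.

**O1–C2 (13 from 12), the key disconnection.** Cutting O1–C2 and C3–I opens ring C to ynone 12, in which the future O1 is still a methyl ether. The cut is placed here because the ynone fixes the oxidation level of all three ring C carbons, so no redox adjustment follows. The forward step must let only the C8a oxygen close, which is why the other ortho oxygen is an ester in 12.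

**C4–C3 (12 from 7 by way of 11, and 10).** The ynone is cut between the carbonyl carbon and the alkyne into acid chloride 11 and terminal alkyne 10, to be joined by an acyl Sonogashira coupling. The more obvious addition of a metal acetylide to aldehyde 6 is avoided. It would place an alkoxide beside the aryl pivalate, which invites acyl transfer and then loss of the carboxylate to an ortho-quinone methide. The catalytic coupling has no such intermediate.

**Ring A (7 from 6, 5, 4, 2 and 1).** Acid 7 comes from aldehyde 6 by oxidation, and 6 from salicylaldehyde 5 by acylation. The C4a–CHO bond of 5 is cut back to phenol 4. An ortho-specific formylation must then pick one of two ortho carbons, and the bulky silyl ether on the future O7 shields the wrong one. Phenol 4 is traced to aldehyde 2 and to commercial 1 by a Baeyer–Villiger oxidation, so the formyl carbon of 1 marks where the fourth oxygen goes and no regiochemical question arises. The silyl ether therefore does three jobs: it steers the formylation, it shields C6 in the key step, and it leaves without a step of its own.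

**Ring B (10 from 9 and 8).** Alkyne 10 is cut back by a one-carbon homologation to aldehyde 9, the acetal-protected form of vanillin 8.

## Alternatives that were turned down

**Alternative 1:** Ring C would be cut at C3–C4 and at C2=C3, with C3 supplied as the carbon of an α-methoxy phosphorus ylide. In the forward step the ylide is C-acylated by a ring A acid chloride and then olefinates the ring B aryl ester carbonyl on the neighbouring phenol oxygen. The product is 5,7-bis(benzyloxy)-3,8-dimethoxy-2-[3-methoxy-4-(triisopropylsilyloxy)phenyl]-4H-chromen-4-one (A1).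
- In its favour: C3 arrives with its methoxy group, so no halogen exchange is needed. The last deprotection of A1 would use fluoride, which is kinder to a prenyl ether than the acid of the chosen route. On both points it is stronger.
- Against it: the acylated ylide is stabilised by the carbonyl group and carries an α-oxygen, so it is a poor nucleophile toward an ester carbonyl and the olefination would need heat. At that temperature transfer of the aroyl group and O-acylation of the ylide compete. A second equivalent of ylide is used up as base. Ring A must still be made with four different oxygens, now with benzyl on O5 and an aroyl ester on the C8a oxygen.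
- Comparison: the step count is similar. The chosen route offers bond formations that each run at low temperature by a well-understood mechanism, and it fixes the choice of O1 through the electronics of an ester rather than through a hand-built ester/ether pair.

**Alternative 2:** Ring C would be cut at C3–C4 of a dialdehyde. An N-heterocyclic carbene turns one aldehyde into an acyl anion equivalent that adds to the other. The product is racemic trans-5,7-bis(benzyloxy)-3-hydroxy-8-methoxy-2-[3-methoxy-4-(triisopropylsilyloxy)phenyl]chroman-4-one (A2).
- In its favour: the C3 oxygen is present from the start, conditions are neutral and metal-free, and no halogen is handled. It is stronger than the chosen route in getting the C3–O bond directly.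
- Against it: the C4 ketone forms only if the ring A aldehyde is the one converted into the acyl anion equivalent. That aldehyde is flanked by two oxygens and is electron-rich, while the aliphatic α-aryloxy aldehyde is more electrophilic, enolisable and able to expel the phenoxide. The two stereocentres of A2 are made only to be destroyed. A2 must then be dehydrogenated to the flavonol and methylated on O3.
- Comparison: that is two extra steps against one iodine-to-methoxy exchange in the chosen route. The chosen route keeps C2–C3 at the alkyne oxidation level, so no redox step follows the ring closure.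

**Alternative 3:** Ring C would be cut at O1–C8a. A hypervalent iodine oxidant converts the para-methoxyphenol part of ring A into a 2-acylbenzoquinone, and the enol oxygen of a 2-methoxy-1,3-diketone adds to C8a. Tautomerisation gives 4-[7-(benzyloxy)-5,8-dihydroxy-3-methoxy-4-oxo-4H-chromen-2-yl]-2-methoxyphenyl 4-methylbenzenesulfonate (A3).
- In its favour: ring A starts from a trioxygenated arene with no regiochemical problem, which is simpler than in the chosen route. The ring B sulfonate is later removed by base, which is safe for the prenyl ether. On both points it is stronger.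
- Against it: the oxidant must spare the enolisable diketone and ring B. The acylquinone is a strong electrophile, so water and the enol carbon compete with the enol oxygen. The hydroquinone A3 is easier to oxidise than the phenol it came from, so over-oxidation is likely. O8 must afterwards be methylated selectively, and a free 5,8-dihydroxyflavone is the substrate class most prone to reclosure onto the other ortho oxygen.
- Comparison: the chosen strategy offers a closing step that is redox-neutral at ring A and irreversible through loss of chloromethane, with the 8-methoxy group in place from the first compound.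

Key step: step 9

Remark on the chemistry: aldehyde 1 and vanillin 8 are taken as the commercial starting materials; fallback compounds with one stereocentre are racemic.

## Route

Step 1
Reactants: 1 3-hydroxy-4,5-dimethoxybenzaldehyde
Product: 2 3,4-dimethoxy-5-(triisopropylsilyloxy)benzaldehyde
Conditions: TIPSCl, imidazole, DMF, rt
Reagents that add atoms: triisopropylsilyl chloride, CC(C)[Si](Cl)(C(C)C)C(C)C
Why: Silylation of a phenol with a silyl chloride and imidazole is routine. The bulky silyl ether is chosen because it later blocks the neighbouring ring carbon and is cleaved in basic methanol.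

Step 2
Reactants: 2 3,4-dimethoxy-5-(triisopropylsilyloxy)benzaldehyde
Product: 4 3,4-dimethoxy-5-(triisopropylsilyloxy)phenol, via aryl formate 3 (not isolated)
Conditions: mCPBA, CH2Cl2, 0 °C to rt; then Et3N (cat.), MeOH, rt
Reagents that add atoms: 3-chloroperbenzoic acid, O=C(OO)c1cccc(Cl)c1
Why: Baeyer–Villiger (Dakin-type) oxidation; the aryl group migrates rather than hydrogen because the ring is electron-rich and has a para methoxy group. The aryl formate is methanolysed under amine catalysis, which should leave the aryl silyl ether intact.

Step 3
Reactants: 4 3,4-dimethoxy-5-(triisopropylsilyloxy)phenol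
Product: 5 6-hydroxy-2,3-dimethoxy-4-(triisopropylsilyloxy)benzaldehyde
Conditions: MgCl2, Et3N, (CH2O)n, MeCN, reflux; dilute HCl work-up
Reagents that add atoms: formaldehyde (as paraformaldehyde), C=O
Why: Magnesium-mediated ortho-formylation (Casnati–Skattebøl): the aryloxymagnesium chloride (ArOMgCl) delivers formaldehyde only ortho to its oxygen, and a second formaldehyde oxidises the benzylic alkoxide to the aldehyde. Of the two ortho carbons, the one beside the triisopropylsilyloxy group is shielded, so the new C–C bond should form between OH and OMe.

Step 4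
Reactants: 5 6-hydroxy-2,3-dimethoxy-4-(triisopropylsilyloxy)benzaldehyde
Product: 6 2-formyl-3,4-dimethoxy-5-(triisopropylsilyloxy)phenyl pivalate
Conditions: PivCl, Et3N, DMAP (10 mol%), CH2Cl2, 0 °C to rt
Reagents that add atoms: pivaloyl chloride, CC(C)(C)C(=O)Cl
Why: DMAP-catalysed O-acylation of the hydrogen-bonded phenol. The pivalate makes this oxygen non-nucleophilic for the ring closure and is hindered enough to last through the next four steps.

Step 5
Reactants: 6 2-formyl-3,4-dimethoxy-5-(triisopropylsilyloxy)phenyl pivalate
Product: 7 2,3-dimethoxy-6-(pivaloyloxy)-4-(triisopropylsilyloxy)benzoic acid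
Conditions: NaClO2, NaH2PO4, 2-methyl-2-butene, t-BuOH–THF–H2O, 0 °C to rt
Reagents that add atoms: NaClO2 (sodium chlorite), [Na+].[O-]Cl=O
Why: Pinnick oxidation of the aldehyde to the acid; buffered chlorite leaves the ester and the silyl ether alone. The alkene scavenges HOCl, which would otherwise chlorinate the electron-rich ring.

Step 6
Reactants: 8 vanillin (4-hydroxy-3-methoxybenzaldehyde)
Product: 9 3-methoxy-4-(methoxymethoxy)benzaldehyde
Conditions: MOMCl, i-Pr2NEt, CH2Cl2, 0 °C to rt
Reagents that add atoms: chloromethyl methyl ether, COCCl
Why: O-alkylation of the phenol with an α-chloro ether (Williamson type). The acetal withstands the basic and organometallic steps that follow.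

Step 7
Reactants: 9 3-methoxy-4-(methoxymethoxy)benzaldehyde
Product: 10 4-ethynyl-2-methoxy-1-(methoxymethoxy)benzene
Conditions: dimethyl (1-diazo-2-oxopropyl)phosphonate, K2CO3, MeOH, 0 °C to rt
Reagents that add atoms: dimethyl (1-diazo-2-oxopropyl)phosphonate, CC(=O)C(=[N+]=[N-])P(=O)(OC)OC
Why: Seyferth–Gilbert homologation in the Ohira–Bestmann form: the diazophosphonate anion made in situ olefinates the aldehyde, and the diazoalkene loses N2 and rearranges to the terminal alkyne. The mild base is compatible with the acetal.

Step 8
Reactants: 7 2,3-dimethoxy-6-(pivaloyloxy)-4-(triisopropylsilyloxy)benzoic acid; 10 4-ethynyl-2-methoxy-1-(methoxymethoxy)benzene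
Product: 12 3,4-dimethoxy-2-{3-[3-methoxy-4-(methoxymethoxy)phenyl]propioloyl}-5-(triisopropylsilyloxy)phenyl pivalate, via acid chloride 11 (not isolated)
Conditions: (COCl)2, DMF (cat.), CH2Cl2, 0 °C to rt, evaporate; then 10, PdCl2(PPh3)2 (2 mol%), CuI (4 mol%), Et3N, THF, rt
Reagents that add atoms: none
Why: Acid chloride formation, then acyl Sonogashira coupling: zerovalent palladium inserts into the C–Cl bond, the alkynylcopper species (ArC≡CCu) transmetalates, and reductive elimination at room temperature forms C4–C3 before CO can be lost. No alkoxide or strong nucleophile is ever beside the aryl pivalate, so acyl transfer cannot occur.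

Step 9
Reactants: 12 3,4-dimethoxy-2-{3-[3-methoxy-4-(methoxymethoxy)phenyl]propioloyl}-5-(triisopropylsilyloxy)phenyl pivalate
Product: 13 3-iodo-8-methoxy-2-[3-methoxy-4-(methoxymethoxy)phenyl]-4-oxo-7-(triisopropylsilyloxy)-4H-chromen-5-yl pivalate
Conditions: ICl (1.2 equiv), CH2Cl2, −78 °C; aq. Na2S2O3
Reagents that add atoms: iodine monochloride, ICl
Why: Iodine monochloride should deliver I+ to the triple bond of 12, and the iodonium ion is opened at the β-carbon, the future C2, where ring B stabilises the positive charge. The nucleophile is the methyl ether oxygen on the ring A carbon that becomes C8a, so ring C closes in 6-endo-dig mode, forming O1–C2 and leaving iodine on C3. Chloride then removes the methyl group from the O-methyl oxonium ion in an SN2 step; chloromethane leaves, which makes the closure irreversible and gives neutral 13. The closest known reaction type is the ICl-induced cyclisation of ortho-methoxyaryl alkynyl ketones to 3-iodochromones, which runs at low temperature and tolerates electron-rich aryl groups on the alkyne. No stereocentre is formed. Two selectivities are needed: only the C8a oxygen may close (the other ortho oxygen is an acylated, non-nucleophilic pivalate, whose carbonyl oxygen could reach C2 only through an eight-membered ring), and iodine must go to the alkyne rather than to an arene (the one free ring A carbon lies between the pivalate and the bulky silyl ether, ring B is deactivated by conjugation with the ynone, and a small excess of reagent at −78 °C keeps arene iodination slow). A 5-exo closure is not expected, because attack at the α-carbon would put the developing cation next to the carbonyl group.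

Step 10
Reactants: 13 3-iodo-8-methoxy-2-[3-methoxy-4-(methoxymethoxy)phenyl]-4-oxo-7-(triisopropylsilyloxy)-4H-chromen-5-yl pivalate
Product: 14 5,7-dihydroxy-3,8-dimethoxy-2-[3-methoxy-4-(methoxymethoxy)phenyl]-4H-chromen-4-one
Conditions: CuI (20 mol%), 1,10-phenanthroline (40 mol%), Cs2CO3, MeOH, 90 °C, sealed tube; aq. NH4Cl
Reagents that add atoms: methanol, CO
Why: Ullmann-type C–O coupling of the C3 iodide with methanol, catalysed by monovalent copper, as used for aryl and vinyl iodides and for halogenated flavones. The same basic methanol transesterifies the pivalate and cleaves the aryl silyl ether, whose aryloxide is a good leaving group because O7 is conjugated with C4=O, so the 5,7-diol is obtained directly.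

Step 11
Reactants: 14 5,7-dihydroxy-3,8-dimethoxy-2-[3-methoxy-4-(methoxymethoxy)phenyl]-4H-chromen-4-one
Product: 15 5-hydroxy-3,8-dimethoxy-2-[3-methoxy-4-(methoxymethoxy)phenyl]-7-(3-methylbut-2-enyloxy)-4H-chromen-4-one
Conditions: prenyl bromide (1.1 equiv), K2CO3 (1.2 equiv), acetone, rt to 45 °C
Reagents that add atoms: 1-bromo-3-methylbut-2-ene, CC(C)=CCBr
Why: Williamson etherification. The 7-OH is the most acidic hydroxyl (a vinylogous acid), the 5-OH is held in a hydrogen bond to C4=O, and O4' is masked, so one equivalent of base should alkylate O7 only.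

Step 12
Reactants: 15 5-hydroxy-3,8-dimethoxy-2-[3-methoxy-4-(methoxymethoxy)phenyl]-7-(3-methylbut-2-enyloxy)-4H-chromen-4-one
Product: 16 5,4'-dihydroxy-3,8,3'-trimethoxy-7-prenyloxyflavone
Conditions: 1 M HCl in MeOH–THF, rt, stopped at full conversion; NaHCO3
Reagents that add atoms: none
Why: Acid-catalysed acetal exchange with methanol (the methoxymethyl group leaves as dimethoxymethane). The acetal ionises through an oxocarbenium ion much faster than the prenyl ether, whose oxygen is a weakly basic vinylogous ester oxygen, and room temperature with a short reaction time should keep the prenyl ether and the ring A pattern intact.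

## Compound list

1 | 3-hydroxy-4,5-dimethoxybenzaldehyde | O=Cc1cc(O)c(OC)c(OC)c1 | starting material
2 | 3,4-dimethoxy-5-(triisopropylsilyloxy)benzaldehyde | O=Cc1cc(OC)c(OC)c(O[Si](C(C)C)(C(C)C)C(C)C)c1 | intermediate
3 | 3,4-dimethoxy-5-(triisopropylsilyloxy)phenyl formate | O=COc1cc(OC)c(OC)c(O[Si](C(C)C)(C(C)C)C(C)C)c1 | intermediate
4 | 3,4-dimethoxy-5-(triisopropylsilyloxy)phenol | Oc1cc(OC)c(OC)c(O[Si](C(C)C)(C(C)C)C(C)C)c1 | intermediate
5 | 6-hydroxy-2,3-dimethoxy-4-(triisopropylsilyloxy)benzaldehyde | O=Cc1c(O)cc(O[Si](C(C)C)(C(C)C)C(C)C)c(OC)c1OC | intermediate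
6 | 2-formyl-3,4-dimethoxy-5-(triisopropylsilyloxy)phenyl pivalate | O=Cc1c(OC(=O)C(C)(C)C)cc(O[Si](C(C)C)(C(C)C)C(C)C)c(OC)c1OC | intermediate
7 | 2,3-dimethoxy-6-(pivaloyloxy)-4-(triisopropylsilyloxy)benzoic acid | OC(=O)c1c(OC(=O)C(C)(C)C)cc(O[Si](C(C)C)(C(C)C)C(C)C)c(OC)c1OC | intermediate
8 | vanillin (4-hydroxy-3-methoxybenzaldehyde) | COc1cc(C=O)ccc1O | starting material
9 | 3-methoxy-4-(methoxymethoxy)benzaldehyde | COCOc1ccc(C=O)cc1OC | intermediate
10 | 4-ethynyl-2-methoxy-1-(methoxymethoxy)benzene | COCOc1ccc(C#C)cc1OC | intermediate
11 | 2,3-dimethoxy-6-(pivaloyloxy)-4-(triisopropylsilyloxy)benzoyl chloride | ClC(=O)c1c(OC(=O)C(C)(C)C)cc(O[Si](C(C)C)(C(C)C)C(C)C)c(OC)c1OC | intermediate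
12 | 3,4-dimethoxy-2-{3-[3-methoxy-4-(methoxymethoxy)phenyl]propioloyl}-5-(triisopropylsilyloxy)phenyl pivalate | COc1c(OC)c(O[Si](C(C)C)(C(C)C)C(C)C)cc(OC(=O)C(C)(C)C)c1C(=O)C#Cc1ccc(OCOC)c(OC)c1 | intermediate
13 | 3-iodo-8-methoxy-2-[3-methoxy-4-(methoxymethoxy)phenyl]-4-oxo-7-(triisopropylsilyloxy)-4H-chromen-5-yl pivalate | O=c1c(I)c(-c2ccc(OCOC)c(OC)c2)oc2c(OC)c(O[Si](C(C)C)(C(C)C)C(C)C)cc(OC(=O)C(C)(C)C)c12 | intermediate
14 | 5,7-dihydroxy-3,8-dimethoxy-2-[3-methoxy-4-(methoxymethoxy)phenyl]-4H-chromen-4-one | COCOc1ccc(-c2oc3c(OC)c(O)cc(O)c3c(=O)c2OC)cc1OC | intermediate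
15 | 5-hydroxy-3,8-dimethoxy-2-[3-methoxy-4-(methoxymethoxy)phenyl]-7-(3-methylbut-2-enyloxy)-4H-chromen-4-one | COCOc1ccc(-c2oc3c(OC)c(OCC=C(C)C)cc(O)c3c(=O)c2OC)cc1OC | intermediate
16 | 5,4'-dihydroxy-3,8,3'-trimethoxy-7-prenyloxyflavone | COc1cc(-c2oc3c(OC)c(OCC=C(C)C)cc(O)c3c(=O)c2OC)ccc1O | target

## Step count and least certain steps

Total: 12 steps. Longest linear sequence: 10 steps (1 to 16 through steps 1–5 and 8–12); the ring B branch adds steps 6 and 7.

**Step 9 (key step).** The likely failure is that ICl attacks the electron-rich ring B or C6, or that traces of acid strip the acetal, while the closure is slowed because the doubly ortho-substituted aryl ketone is twisted out of plane. The fallback makes ring B electron-poor and acid-proof for the halonium step and puts the acetal on afterwards. It sets out from alkyne 10 and acid chloride 11. Treating 10 with HCl in MeOH gives 4-ethynyl-2-methoxyphenol F1, and Ac2O with pyridine gives 4-ethynyl-2-methoxyphenyl acetate F2. Coupling F2 with 11 under the conditions of step 8 gives the ynone acetate F3, and ICl at −78 °C gives the iodochromone acetate F4. Cleaving the aryl acetate beside the hindered pivalate (NH4OAc, aqueous MeOH, rt) gives the 4'-phenol F5, and MOMCl with i-Pr2NEt brings the route back at 13.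

**Step 10.** Once the pivalate and silyl ether have gone, the substrate is an electron-rich bis-phenoxide, and reduction of the C–I bond or addition of methoxide at C2 with opening of ring C may outrun the C–O coupling. The fallback makes the C3–O bond by oxidation of a C–B bond while the protecting groups are still on. It sets out from 13. Miyaura borylation (B2pin2, PdCl2(dppf), KOAc, dioxane, 80 °C) gives the 3-boronate F6, and NaBO3·4H2O in THF–H2O gives the flavonol F7. MeI with K2CO3 in acetone gives the 3-methyl ether F8, and K2CO3 in MeOH removes the pivalate and the silyl ether to return at 14.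

**Step 12.** The acid needed for the acetal may ionise the prenyl ether, with loss of the prenyl group or its shift to carbon, and may start reclosure of ring C onto the 5-oxygen. The fallback removes the acetal before any prenyl group is present and relies on acidity for the alkylation. It sets out from 14. HCl in MeOH at 40 °C gives 5,7-dihydroxy-2-(4-hydroxy-3-methoxyphenyl)-3,8-dimethoxy-4H-chromen-4-one F9. A Mitsunobu reaction with one equivalent of 3-methylbut-2-en-1-ol (PPh3, DIAD, THF, 0 °C) should etherify the most acidic hydroxyl, 7-OH, and return at 16.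

**Step 8.** Coupling of the hindered acid chloride may be slow, so that decarbonylation at palladium or oxidative dimerisation of the alkyne takes over. The fallback forms C4–C3 by carbonyl addition before the ester is in place. It sets out from salicylaldehyde 5 and alkyne 10. Addition of the lithium acetylide of 10 (ArC≡CLi, 2.2 equiv, from n-BuLi, THF, −78 °C) to 5 gives the racemic propargylic alcohol phenol F10. Acylation of the phenol only (PivCl, Et3N, CH2Cl2, −20 °C, no DMAP) gives the racemic pivalate alcohol F11, and MnO2 in CH2Cl2 returns at 12. Because the ester is introduced after the alkoxide has been quenched, acyl transfer is avoided.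

**Step 3.** Formylation may occur partly at the other ortho carbon, or stop at the hydroxymethyl stage. The fallback uses directed ortho-metalation, where the site between two oxygen donors is the only one a base can reach. It sets out from phenol 4. MOMCl with i-Pr2NEt gives the acetal F12. n-BuLi with TMEDA in THF at 0 °C, then DMF, gives the aldehyde F13. Dilute HCl in MeOH at rt removes the acetal and returns at 5.

## Further compounds

F1 | step 9 | 4-ethynyl-2-methoxyphenol | C#Cc1ccc(O)c(OC)c1
F2 | step 9 | 4-ethynyl-2-methoxyphenyl acetate | CC(=O)Oc1ccc(C#C)cc1OC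
F3 | step 9 | 2-{3-[4-(acetyloxy)-3-methoxyphenyl]propioloyl}-3,4-dimethoxy-5-(triisopropylsilyloxy)phenyl pivalate | COc1c(OC)c(O[Si](C(C)C)(C(C)C)C(C)C)cc(OC(=O)C(C)(C)C)c1C(=O)C#Cc1ccc(OC(C)=O)c(OC)c1
F4 | step 9 | 2-[4-(acetyloxy)-3-methoxyphenyl]-3-iodo-8-methoxy-4-oxo-7-(triisopropylsilyloxy)-4H-chromen-5-yl pivalate | CC(=O)Oc1ccc(-c2oc3c(OC)c(O[Si](C(C)C)(C(C)C)C(C)C)cc(OC(=O)C(C)(C)C)c3c(=O)c2I)cc1OC
F5 | step 9 | 2-(4-hydroxy-3-methoxyphenyl)-3-iodo-8-methoxy-4-oxo-7-(triisopropylsilyloxy)-4H-chromen-5-yl pivalate | COc1cc(-c2oc3c(OC)c(O[Si](C(C)C)(C(C)C)C(C)C)cc(OC(=O)C(C)(C)C)c3c(=O)c2I)ccc1O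
F6 | step 10 | 8-methoxy-2-[3-methoxy-4-(methoxymethoxy)phenyl]-4-oxo-3-(4,4,5,5-tetramethyl-1,3,2-dioxaborolan-2-yl)-7-(triisopropylsilyloxy)-4H-chromen-5-yl pivalate | COCOc1ccc(-c2oc3c(OC)c(O[Si](C(C)C)(C(C)C)C(C)C)cc(OC(=O)C(C)(C)C)c3c(=O)c2B4OC(C)(C)C(C)(C)O4)cc1OC
F7 | step 10 | 3-hydroxy-8-methoxy-2-[3-methoxy-4-(methoxymethoxy)phenyl]-4-oxo-7-(triisopropylsilyloxy)-4H-chromen-5-yl pivalate | COCOc1ccc(-c2oc3c(OC)c(O[Si](C(C)C)(C(C)C)C(C)C)cc(OC(=O)C(C)(C)C)c3c(=O)c2O)cc1OC
F8 | step 10 | 3,8-dimethoxy-2-[3-methoxy-4-(methoxymethoxy)phenyl]-4-oxo-7-(triisopropylsilyloxy)-4H-chromen-5-yl pivalate | COCOc1ccc(-c2oc3c(OC)c(O[Si](C(C)C)(C(C)C)C(C)C)cc(OC(=O)C(C)(C)C)c3c(=O)c2OC)cc1OC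
F9 | step 12 | 5,7-dihydroxy-2-(4-hydroxy-3-methoxyphenyl)-3,8-dimethoxy-4H-chromen-4-one | COc1cc(-c2oc3c(OC)c(O)cc(O)c3c(=O)c2OC)ccc1O
F10 | step 8 | 2-{1-hydroxy-3-[3-methoxy-4-(methoxymethoxy)phenyl]prop-2-yn-1-yl}-3,4-dimethoxy-5-(triisopropylsilyloxy)phenol (racemic) | COc1c(OC)c(O[Si](C(C)C)(C(C)C)C(C)C)cc(O)c1C(O)C#Cc1ccc(OCOC)c(OC)c1
F11 | step 8 | 2-{1-hydroxy-3-[3-methoxy-4-(methoxymethoxy)phenyl]prop-2-yn-1-yl}-3,4-dimethoxy-5-(triisopropylsilyloxy)phenyl pivalate (racemic) | COc1c(OC)c(O[Si](C(C)C)(C(C)C)C(C)C)cc(OC(=O)C(C)(C)C)c1C(O)C#Cc1ccc(OCOC)c(OC)c1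
F12 | step 3 | [3,4-dimethoxy-5-(methoxymethoxy)phenoxy]triisopropylsilane | COCOc1cc(OC)c(OC)c(O[Si](C(C)C)(C(C)C)C(C)C)c1
F13 | step 3 | 2,3-dimethoxy-6-(methoxymethoxy)-4-(triisopropylsilyloxy)benzaldehyde | O=Cc1c(OCOC)cc(O[Si](C(C)C)(C(C)C)C(C)C)c(OC)c1OC
A1 | alternative 1 | 5,7-bis(benzyloxy)-3,8-dimethoxy-2-[3-methoxy-4-(triisopropylsilyloxy)phenyl]-4H-chromen-4-one | COc1c(-c2ccc(O[Si](C(C)C)(C(C)C)C(C)C)c(OC)c2)oc2c(OC)c(OCc3ccccc3)cc(OCc3ccccc3)c2c1=O
A2 | alternative 2 | racemic trans-5,7-bis(benzyloxy)-3-hydroxy-8-methoxy-2-[3-methoxy-4-(triisopropylsilyloxy)phenyl]chroman-4-one (one enantiomer drawn) | COc1cc(ccc1O[Si](C(C)C)(C(C)C)C(C)C)[C@H]1Oc2c(OC)c(OCc3ccccc3)cc(OCc3ccccc3)c2C(=O)[C@@H]1O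
A3 | alternative 3 | 4-[7-(benzyloxy)-5,8-dihydroxy-3-methoxy-4-oxo-4H-chromen-2-yl]-2-methoxyphenyl 4-methylbenzenesulfonate | COc1c(-c2ccc(OS(=O)(=O)c3ccc(C)cc3)c(OC)c2)oc2c(O)c(OCc3ccccc3)cc(O)c2c1=O
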